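Remark on the chemistry: guaiane numbering is used. C1/C5 are the ring-fusion carbons, ring A is C1–C5, ring B is C1, C5–C10, C7 bears i-Pr, C8 the ester and C10 the carbinol. In the target H-1, H-7, H-8, 10-CH3 and the oxirane O are α; H-5, 4-CH3, 7-i-Pr, O-8 and 10-OH are β. 3-Bromocyclopent-2-en-1-one, prop-2-yn-1-ol and all reagents are taken as commercial.

**Retrosynthetic overview**
- Last steps: the 3α,4α-oxirane comes from the C3=C4 alkene by reagent-controlled epoxidation, and the veratrate from the 8β,10β-diol. Both ring B oxygens come from one ketone/enol ether pair.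
- Enabling feature: in ring B the oxygen-bearing C8 and C10 flank CH2-9, so ring B is a masked cycloheptane-1,3-dione. A temporary C8–C10 bond turns it into a cis-1,2-dialkenylcyclopropane-1,2-diolate, whose [3,3] shift joins C5 and C6.
- Key disconnection: C8–C9 and C5–C6 in one flask, back to the lithium enolate of a 1-acetylcyclopentene (C9, C10, C1, C5 and ring A) and an α-isopropylacryloylsilane (C8, C7, C6).
- Ring order: ring A is bought; a transient cyclopropane and then ring B form in the key step; the oxirane is closed last.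
- Stereo relay: 4α-OBn → C5 → C1 (cis) → C10. The C4 ketone then inverts C5 to the trans fusion and carries the C3=C4–CH3 unit; C7 and C8 follow on the trans-fused chair.

Key step: step 7

**Route**

Step 1
Reactants: 1 3-bromocyclopent-2-en-1-one
Product: 2 (1R)-3-bromocyclopent-2-en-1-ol
Conditions: (S)-2-methyl-CBS-oxazaborolidine (10 mol %), BH3·SMe2, THF, −20 °C; H2O
Reagents that add atoms: none
Why: Corey–Bakshi–Shibata reduction: with the bromoalkenyl arm as the large and CH2 as the small substituent, the (S)-catalyst should deliver hydride to the face that gives the (R)-carbinol, the later 4α-oxygen.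

Step 2
Reactants: 2 (1R)-3-bromocyclopent-2-en-1-ol
Product: 3 benzyl (1R)-3-bromocyclopent-2-en-1-yl ether
Conditions: NaH, BnBr, THF, 0 °C → rt
Reagents that add atoms: benzyl bromide, BrCc1ccccc1
Why: Williamson ether synthesis; the C–O bond at the stereocentre is not touched, and benzyl survives organolithium and amide bases and leaves later under neutral hydrogenolysis.

Step 3
Reactants: 3 benzyl (1R)-3-bromocyclopent-2-en-1-yl ether
Product: 5 1-[(3R)-3-(benzyloxy)cyclopent-1-en-1-yl]ethan-1-one, via alkenyllithium 4 (not isolated)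
Conditions: t-BuLi (2.1 equiv), Et2O, −78 °C; MeC(O)N(OMe)Me; 1 M HCl
Reagents that add atoms: N-methoxy-N-methylacetamide, CC(=O)N(C)OC
Why: Bromine–lithium exchange followed by Weinreb ketone synthesis; the chelated tetrahedral adduct stops at the ketone, the alkenyllithium keeps the double-bond position, and C4 is untouched.

Step 4
Reactants: 6 prop-2-yn-1-ol
Product: 7 3-methyl-2-methylidenebutan-1-ol
Conditions: i-PrMgCl (2.5 equiv), CuI (10 mol %), THF, −10 °C → rt; 1 M HCl
Reagents that add atoms: isopropylmagnesium chloride, CC(C)[Mg]Cl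
Why: Copper-catalysed carbomagnesiation of a propargylic alkoxide: isopropyl adds to the internal alkyne carbon because magnesium ends in a five-membered alkoxide chelate, and protonolysis gives the 2-substituted allylic alcohol (no stereocentre).

Step 5
Reactants: 7 3-methyl-2-methylidenebutan-1-ol
Product: 9 1-[tert-butyl(dimethyl)silyl]-3-methyl-2-methylidenebutan-1-ol (racemic), via allyl silyl ether 8 (not isolated)
Conditions: n-BuLi, THF, −78 °C; t-BuMe2SiCl, → rt; t-BuLi, −78 → −40 °C; AcOH
Reagents that add atoms: tert-butyldimethylsilyl chloride, CC(C)(C)[Si](C)(C)Cl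
Why: O-Silylation, allylic α-lithiation and retro-Brook (silyl-Wittig) rearrangement in one flask, driven by the change from carbanion to alkoxide; the new carbinol centre is racemic and is erased in step 6.

Step 6
Reactants: 9 1-[tert-butyl(dimethyl)silyl]-3-methyl-2-methylidenebutan-1-ol
Product: 10 1-[tert-butyl(dimethyl)silyl]-3-methyl-2-methylidenebutan-1-one
Conditions: (COCl)2, DMSO, CH2Cl2, −78 °C; Et3N
Reagents that add atoms: none
Why: Swern oxidation, the standard mild oxidation of α-hydroxysilanes to acylsilanes, runs below −60 °C without acid or free alkoxide, so no Brook-type loss of silicon should occur.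

Step 7
Reactants: 5 1-[(3R)-3-(benzyloxy)cyclopent-1-en-1-yl]ethan-1-one; 10 1-[tert-butyl(dimethyl)silyl]-3-methyl-2-methylidenebutan-1-one
Product: 15 cis-fused hydroazulenone (C10 ketone; C7=C8 tert-butyldimethylsilyl enol ether with i-Pr on C7; 4α-OBn; H-1α; H-5α), via lithium dienolate 11 (not isolated), via silyl carbinolate 12 (not isolated), via divinylcyclopropanolate 13 (not isolated), via cycloheptadienolate 14 (not isolated)
Conditions: LDA, THF, −78 °C; 10, −80 → −30 °C; AcOH, −78 °C
Reagents that add atoms: none
Why: Kinetic deprotonation of the acetyl CH3 gives cross-conjugated dienolate 11, whose CH2 adds 1,2 to the acylsilane carbonyl (C8–C9 bond, 12); the alkoxide triggers a 1,2-Brook shift, the siloxyallyl anion attacks the C10 ketone to make the temporary C8–C10 bond of 13, and an anion-accelerated oxy-Cope shift forms C5–C6 while cleaving C8–C10 to give 14. The closest known reaction type is the Brook rearrangement-mediated [3+4] annulation of acryloylsilanes with lithium enolates of alkenyl methyl ketones, 1-acetylcycloalkenes included; only the substitution of 10 (alkyl on C7, none on C6) is new. The cyclopropane closes 3-exo-trig, and ring B is closed not end to end but by [3,3] ring expansion through the boat transition state open only to the cis-dialkenyl isomer. C5 is set because the siloxyallyl unit can fold only over the β face of ring A, anti to the 4α-benzyloxy group next to C5. C1 is set in the quench, since AcOH protonates 14 on the face anti to the new C5–C6 bond, which gives the cis fusion on purpose. The step needs three selectivities: 1,2- over 1,4-addition (hard lithium enolate at −80 °C, long C–Si bond and very electrophilic C=O, an α-branch that twists the C=C out of conjugation, irreversible Brook step); [3+4] over [3+2] closure (the alkenyl group on C10 opens the Cope channel); and differentiation of the two oxygens (O8 leaves as a hindered tetrasubstituted silyl enol ether, O10 as a free ketone).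

Step 8
Reactants: 15 cis-fused hydroazulenone
Product: 16 tertiary alcohol (10α-CH3, 10β-OH; otherwise as 15)
Conditions: CeCl3, MeLi, THF, −78 °C; pH 7 buffer
Reagents that add atoms: methyllithium, [Li]C
Why: Organocerium 1,2-addition: the non-basic reagent leaves the acidic H-9 and H-1 alone, so the enol ether does not move into conjugation and C1 does not epimerise, and it should attack from the convex α face of the cis-fused bicycle (syn to H-1, anti to C2), which sets 10α-CH3/10β-OH.

Step 9
Reactants: 16 tertiary alcohol
Product: 17 4α,10β-diol (silyl enol ether retained)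
Conditions: H2 (1 atm), Pd(OH)2/C, EtOAc, rt
Reagents that add atoms: none
Why: Catalytic hydrogenolysis of the benzyl ether under neutral conditions; the hindered tetrasubstituted silyl enol ether is the only alkene and should not be hydrogenated, and no stereocentre is touched.

Step 10
Reactants: 17 4α,10β-diol
Product: 19 trans-fused C4 ketone (H-1α, H-5β), via cis-fused ketone 18 (not isolated)
Conditions: SO3·pyridine, DMSO, Et3N, CH2Cl2, 0 °C; then DBU, rt
Reagents that add atoms: none
Why: Parikh–Doering oxidation of the only secondary alcohol in a basic medium that spares the enol ether, then thermodynamic epimerisation α to the new ketone: C5 should invert because the cis isomer must hold C2 or C4 axial on ring B whereas the trans isomer holds both equatorial, and the enol ether, conjugated to no carbonyl, cannot migrate.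

Step 11
Reactants: 19 trans-fused C4 ketone
Product: 21 C3=C4 enol triflate, via dilithium alkoxide enolate 20 (not isolated)
Conditions: LDA (2.2 equiv), THF, −78 °C; N-(5-chloropyridin-2-yl)triflimide; AcOH
Reagents that add atoms: N-(5-chloropyridin-2-yl)bis(trifluoromethanesulfonimide), O=S(=O)(N(c1ccc(Cl)cn1)S(=O)(=O)C(F)(F)F)C(F)(F)F
Why: Kinetic enolate formation at CH2-3 rather than at the tertiary ring-fusion H-5, followed by O-triflation, fixes the double bond at C3=C4 without touching C5; the hindered tertiary lithium alkoxide should stay inert.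

Step 12
Reactants: 21 C3=C4 enol triflate
Product: 22 4-methyl C3=C4 alkene (silyl enol ether and 10β-OH retained)
Conditions: Me4Sn, Pd(PPh3)4 (5 mol %), LiCl, THF, 65 °C
Reagents that add atoms: tetramethylstannane, C[Sn](C)(C)C
Why: Stille coupling of an alkenyl triflate under neutral conditions (oxidative addition to zerovalent palladium, chloride exchange, methyl transfer) keeps the alkene position and tolerates the free alcohol and the enol ether.

Step 13
Reactants: 22 4-methyl C3=C4 alkene
Product: 24 β-hydroxy ketone (C8 ketone, H-7α, 7β-i-Pr), via ammonium enolate 23 (not isolated)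
Conditions: Bu4NF, AcOH, THF, −78 → −20 °C
Reagents that add atoms: none
Why: Buffered fluoride desilylation with kinetic enolate protonation: in the chair cycloheptene forced by the trans fusion (C1 apex on the α side) the β face of C7=C8 is the inner face screened by the axial 10β-OH and H-5β, so AcOH should protonate C7 from α, and buffer and cold suppress later epimerisation and retro-aldol cleavage.

Step 14
Reactants: 24 β-hydroxy ketone
Product: 26 8β,10β-diol, via diethylborinate chelate 25 (not isolated)
Conditions: Et2BOMe, THF–MeOH, −78 °C; NaBH4; MeOH co-evaporation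
Reagents that add atoms: none
Why: Narasaka–Prasad syn reduction: O8 must stay on the β side to keep the boron chelate with O10, so external hydride should come from the α face, which is also anti to the 7β-isopropyl group, and sets H-8α/8β-OH.

Step 15
Reactants: 26 8β,10β-diol
Product: 27 8β-(3,4-dimethoxybenzoyloxy) alkene
Conditions: 3,4-(MeO)2C6H3COCl, Et3N, DMAP, CH2Cl2, 0 → 40 °C
Reagents that add atoms: 3,4-dimethoxybenzoyl chloride, COc1ccc(C(=O)Cl)cc1OC
Why: DMAP-catalysed acylation through the acylpyridinium ion reaches only the secondary 8-OH, the tertiary 10-OH being inert, and no stereocentre is touched.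

Step 16
Reactants: 27 8β-(3,4-dimethoxybenzoyloxy) alkene
Product: 28 CNP0304846.1
Conditions: D-fructose-derived Shi ketone (30 mol %), Oxone (2KHSO5·KHSO4·K2SO4), K2CO3, Bu4NHSO4, MeCN–(MeO)2CH2/aq Na2B4O7 buffer, 0 °C
Reagents that add atoms: potassium peroxymonosulfate, [K+].[O-]S(=O)(=O)OO
Why: Shi epoxidation: the two faces of the trans-fused cyclopentene differ little, so the spiro transition state of the D-fructose-derived dioxirane, which places the single vinylic H in its hindered quadrant, should decide for the (3R,4S)-oxirane on the α face, and the basic buffer keeps the 10β-OH from opening the product.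

**Compound list**
1 | 3-bromocyclopent-2-en-1-one | O=C1C=C(Br)CC1 | starting material
2 | (1R)-3-bromocyclopent-2-en-1-ol | O[C@H]1C=C(Br)CC1 | intermediate
3 | benzyl (1R)-3-bromocyclopent-2-en-1-yl ether | BrC1=C[C@H](OCc2ccccc2)CC1 | intermediate
4 | [(3R)-3-(benzyloxy)cyclopent-1-en-1-yl]lithium | [Li]C1=C[C@H](OCc2ccccc2)CC1 | intermediate
5 | 1-[(3R)-3-(benzyloxy)cyclopent-1-en-1-yl]ethan-1-one | CC(=O)C1=C[C@H](OCc2ccccc2)CC1 | intermediate
6 | prop-2-yn-1-ol | C#CCO | starting material
7 | 3-methyl-2-methylidenebutan-1-ol | C=C(CO)C(C)C | intermediate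
8 | tert-butyl(dimethyl)[(3-methyl-2-methylidenebutyl)oxy]silane | C=C(CO[Si](C)(C)C(C)(C)C)C(C)C | intermediate
9 | 1-[tert-butyl(dimethyl)silyl]-3-methyl-2-methylidenebutan-1-ol (racemic) | C=C(C(C)C)C(O)[Si](C)(C)C(C)(C)C | intermediate
10 | 1-[tert-butyl(dimethyl)silyl]-3-methyl-2-methylidenebutan-1-one | C=C(C(C)C)C(=O)[Si](C)(C)C(C)(C)C | intermediate
11 | lithium dienolate of 5 | [Li]OC(=C)C1=C[C@H](OCc2ccccc2)CC1 | intermediate
12 | lithium α-silyl carbinolate, 1,2-adduct (C8 epimers) | CC(C)C(=C)C(O[Li])(CC(=O)C1=C[C@H](OCc2ccccc2)CC1)[Si](C)(C)C(C)(C)C | intermediate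
13 | lithium cis-1,2-dialkenyl-2-silyloxycyclopropan-1-olate | [Li]O[C@]2(C[C@]2(O[Si](C)(C)C(C)(C)C)C(=C)C(C)C)C1=C[C@H](OCc3ccccc3)CC1 | intermediate
14 | lithium cycloheptadienolate (C1=C10 enolate, H-5α) | CC(C)C1=C(O[Si](C)(C)C(C)(C)C)CC(O[Li])=C2CC[C@@H](OCc3ccccc3)[C@@H]2C1 | intermediate
15 | cis-fused hydroazulenone (C10 ketone, C7=C8 silyl enol ether, 4α-OBn, H-1α, H-5α) | CC(C)C1=C(O[Si](C)(C)C(C)(C)C)CC(=O)[C@@H]2CC[C@@H](OCc3ccccc3)[C@@H]2C1 | intermediate
16 | tertiary alcohol (10α-CH3, 10β-OH) | CC(C)C1=C(O[Si](C)(C)C(C)(C)C)C[C@](C)(O)[C@@H]2CC[C@@H](OCc3ccccc3)[C@@H]2C1 | intermediate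
17 | 4α,10β-diol | CC(C)C1=C(O[Si](C)(C)C(C)(C)C)C[C@](C)(O)[C@@H]2CC[C@@H](O)[C@@H]2C1 | intermediate
18 | cis-fused C4 ketone (H-5α) | CC(C)C1=C(O[Si](C)(C)C(C)(C)C)C[C@](C)(O)[C@@H]2CCC(=O)[C@@H]2C1 | intermediate
19 | trans-fused C4 ketone (H-5β) | CC(C)C1=C(O[Si](C)(C)C(C)(C)C)C[C@](C)(O)[C@@H]2CCC(=O)[C@H]2C1 | intermediate
20 | dilithium 10-alkoxide C3=C4 enolate | CC(C)C1=C(O[Si](C)(C)C(C)(C)C)C[C@](C)(O[Li])[C@@H]2CC=C(O[Li])[C@H]2C1 | intermediate
21 | C3=C4 enol triflate | CC(C)C1=C(O[Si](C)(C)C(C)(C)C)C[C@](C)(O)[C@@H]2CC=C(OS(=O)(=O)C(F)(F)F)[C@H]2C1 | intermediate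
22 | 4-methyl C3=C4 alkene | CC(C)C1=C(O[Si](C)(C)C(C)(C)C)C[C@](C)(O)[C@@H]2CC=C(C)[C@H]2C1 | intermediate
23 | tetrabutylammonium C7=C8 enolate | CC(C)C1=C([O-])C[C@](C)(O)[C@@H]2CC=C(C)[C@H]2C1.CCCC[N+](CCCC)(CCCC)CCCC | intermediate
24 | β-hydroxy ketone (C8 ketone, 7β-i-Pr) | O=C1C[C@](C)(O)[C@@H]2CC=C(C)[C@H]2C[C@@H]1C(C)C | intermediate
25 | 10-O-diethylborinate of 24 | O=C1C[C@](C)(OB(CC)CC)[C@@H]2CC=C(C)[C@H]2C[C@@H]1C(C)C | intermediate
26 | 8β,10β-diol | O[C@@H]1C[C@](C)(O)[C@@H]2CC=C(C)[C@H]2C[C@@H]1C(C)C | intermediate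
27 | 8β-(3,4-dimethoxybenzoyloxy) alkene | COc1ccc(C(=O)O[C@@H]2C[C@](C)(O)[C@@H]3CC=C(C)[C@H]3C[C@@H]2C(C)C)cc1OC | intermediate
28 | CNP0304846.1 | COc1ccc(C(=O)O[C@@H]2C[C@](C)(O)[C@@H]3C[C@H]4O[C@@]4(C)[C@H]3C[C@@H]2C(C)C)cc1OC | target

**Step count**
- Total steps: 16.
- Longest linear sequence: 13 steps (steps 1–3 or 4–6, then 7–16).

**Steps most likely to fail**

Step 7.
- Risk: the dienolate may add in conjugate fashion to the unsubstituted CH2 terminus of the acylsilane. A slow Brook shift may also let the 1,2-adduct revert.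
- Fallback (from 5 and 10, back at 15): the two events are separated. Ketone 5 is converted with Me3SiOTf/Et3N into the trimethylsilyl dienol ether F1. This is added to the BF3·OEt2-activated acylsilane carbonyl of 10 in a Mukaiyama aldol reaction at −78 °C. No free enolate is present, and the neutral α-silyl carbinol F2 can be isolated. NaN(SiMe3)2 in THF (−78 → 0 °C) then starts the Brook shift, cyclopropanolate formation and oxy-Cope rearrangement from the preformed C8–C9 bond. An AcOH quench returns to 15.

Step 13.
- Risk: protonation may occur on both faces, or the ketone may enolise after it has formed. Either process scrambles C7.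
- Fallback (from 24 as a mixture of C7 epimers, back at 26): kinetic protonation is replaced by dynamic kinetic resolution. The mixture is silylated at O10 (Me3SiOTf, 2,6-lutidine) to the trimethylsilyl ether F3, which blocks retro-aldol cleavage. Hydrogenation follows with RuCl2(binap)(dpen)/KOt-Bu in i-PrOH under H2, using the catalyst enantiomer matched to the 8β-alcohol. It interconverts the C7 epimers and reduces only the one that leads to the cis-2-alkylcycloalkanol, giving the silyl ether alcohol F4. K2CO3/MeOH removes the silyl group and gives 26.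

Step 16.
- Risk: reagent control may be too weak on a nearly unbiased alkene, and hydrogen bonding to the 10β-OH may draw the oxidant to the β face.
- Fallback (from 27, back at 28): the directing effect is used and the oxirane is then inverted. VO(acac)2/t-BuOOH should epoxidise syn to the 10β-OH and give the β-epoxide F5. Dilute HClO4 in THF–H2O opens it at the tertiary C4 with inversion to the 3β,4α-diol F6; the 10-OH sits on the β face and cannot reach the backside. MsCl/Et3N esterifies only the secondary 3-OH to the mesylate F7. With K2CO3/MeOH the 4α-alkoxide displaces the 3β-mesylate with inversion, which closes the α-oxirane of 28.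

**Further compounds**
F1 | step 7 | ({1-[(3R)-3-(benzyloxy)cyclopent-1-en-1-yl]ethenyl}oxy)trimethylsilane | C=C(O[Si](C)(C)C)C1=C[C@H](OCc2ccccc2)CC1
F2 | step 7 | α-silyl carbinol, Mukaiyama aldol adduct of F1 and 10 (C8 epimers) | CC(C)C(=C)C(O)(CC(=O)C1=C[C@H](OCc2ccccc2)CC1)[Si](C)(C)C(C)(C)C
F3 | step 13 | 10-O-trimethylsilyl ether of 24 (C7 epimers) | O=C1C[C@](C)(O[Si](C)(C)C)[C@@H]2CC=C(C)[C@H]2CC1C(C)C
F4 | step 13 | 10-O-trimethylsilyl ether of 26 | O[C@@H]1C[C@](C)(O[Si](C)(C)C)[C@@H]2CC=C(C)[C@H]2C[C@@H]1C(C)C
F5 | step 16 | 3β,4β-epoxide, epimer of 28 at the oxirane | COc1ccc(C(=O)O[C@@H]2C[C@](C)(O)[C@@H]3C[C@@H]4O[C@]4(C)[C@H]3C[C@@H]2C(C)C)cc1OC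
F6 | step 16 | 3β,4α,10β-triol 8-veratrate | COc1ccc(C(=O)O[C@@H]2C[C@](C)(O)[C@@H]3C[C@H](O)[C@@](C)(O)[C@H]3C[C@@H]2C(C)C)cc1OC
F7 | step 16 | 3β-mesylate of F6 | COc1ccc(C(=O)O[C@@H]2C[C@](C)(O)[C@@H]3C[C@H](OS(C)(=O)=O)[C@@](C)(O)[C@H]3C[C@@H]2C(C)C)cc1OC
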